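**Plan**

- Numbering: C1 bears the pendant aryl, C2 and C3 bear the CH2O carbons C2a and C3a, C4 is the benzylic CH2, ring A is the aromatic ring C4a–C8a, ring B is the carbocycle.
- Retrosynthesis cuts, in order: the C2a–O ester bond (coumaroyl), the C1–C2 bond of ring B, the C1–C8a aryl–carbinol bond, and the C3–C2 bond (allyl unit on an acyl oxazolidinone).
- Enabling feature: the free hydroxyl of the pendant ring is para to C1, so C1 can become the exocyclic carbon of a p-quinone methide; C2 is alpha to C2a, so with C2a as an aldehyde C2 is an enamine carbon that can add to C1.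
- Forward: ring A (from O-benzylvanillin) receives the C4–C3–C3a chain and the allyl unit (C2, C2a), the pendant ring (from vanillin) is attached at C1 by aryllithium addition, ring B closes last, then reduction, esterification and debenzylation.
- Stereochemistry: C3 comes from (S)-4-benzyl-oxazolidinone (Evans allylation); C1 and C2 are relayed from C3 in a chair-like ring closure, and C2 can still equilibrate through the enamine.

Key step: step 11

Remark: C1 is carried as both carbinol epimers from step 8 to step 10 because it becomes planar in step 11; compounds 1 and 28 are assumed to be bought as such.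

**Route**

Step 1
Reactants: 1 4-(benzyloxy)-3-methoxybenzaldehyde
Product: 2 4-(benzyloxy)-2-bromo-5-methoxybenzaldehyde
Conditions: Br2, NaOAc, AcOH, rt
Reagents that add atoms: bromine, BrBr
Why: Electrophilic aromatic bromination of 4-O-alkylvanillins goes para to the methoxy group and ortho to the formyl group, which is the future C8a, and the acetate buffer keeps HBr from the benzyl ether.

Step 2
Reactants: 2 4-(benzyloxy)-2-bromo-5-methoxybenzaldehyde; 3 Meldrum's acid
Product: 7 3-[4-(benzyloxy)-2-bromo-5-methoxyphenyl]propanoic acid, via arylidene Meldrum's acid 4 (not isolated), via benzyl Meldrum's acid 5 (not isolated), via arylmethylmalonic acid 6 (not isolated)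
Conditions: HCO2H–Et3N (5:2), 95–100 °C; then aq. HCl
Reagents that add atoms: none
Why: Knoevenagel condensation, conjugate reduction of the arylidene by formate (hydride transfer) and hydrolysis with decarboxylation run in one pot without a hydrogenation catalyst, so the aryl bromide and the benzyl ether should be untouched.

Step 3
Reactants: 7 3-[4-(benzyloxy)-2-bromo-5-methoxyphenyl]propanoic acid; 8 (S)-4-benzyl-1,3-oxazolidin-2-one
Product: 10 (4S)-4-benzyl-3-{3-[4-(benzyloxy)-2-bromo-5-methoxyphenyl]propanoyl}-1,3-oxazolidin-2-one, via mixed pivalic anhydride 9 (not isolated)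
Conditions: t-BuCOCl, Et3N, THF, −20 °C; then 8, LiCl, rt
Reagents that add atoms: none
Why: N-acylation of the oxazolidinone through the mixed pivalic anhydride with LiCl/Et3N activation is the standard preparation of Evans imides from free acids.

Step 4
Reactants: 10 (4S)-4-benzyl-3-{3-[4-(benzyloxy)-2-bromo-5-methoxyphenyl]propanoyl}-1,3-oxazolidin-2-one; 11 allyl iodide
Product: 13 (4S)-4-benzyl-3-{(2S)-2-[4-(benzyloxy)-2-bromo-5-methoxybenzyl]pent-4-enoyl}-1,3-oxazolidin-2-one, via sodium (Z)-enolate 12 (not isolated)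
Conditions: NaN(SiMe3)2, THF, −78 °C; then 11, −78 to −45 °C
Reagents that add atoms: none
Why: In this Evans asymmetric alkylation the chelated (Z)-enolate is allylated on the face opposite the C4 benzyl group of the auxiliary, which sets the future C3 (2S here) with high diastereoselectivity expected.

Step 5
Reactants: 13 (4S)-4-benzyl-3-{(2S)-2-[4-(benzyloxy)-2-bromo-5-methoxybenzyl]pent-4-enoyl}-1,3-oxazolidin-2-one
Product: 14 (2S)-2-[4-(benzyloxy)-2-bromo-5-methoxybenzyl]pent-4-en-1-ol
Conditions: LiBH4, MeOH (1 equiv), THF, 0 °C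
Reagents that add atoms: none
Why: Reductive cleavage of the imide by LiBH4 gives the C3a carbinol without epimerization, leaves the aryl bromide and the alkene alone and returns the auxiliary.

Step 6
Reactants: 14 (2S)-2-[4-(benzyloxy)-2-bromo-5-methoxybenzyl]pent-4-en-1-ol
Product: 15 1-(benzyloxy)-4-{(2S)-2-[(benzyloxy)methyl]pent-4-en-1-yl}-5-bromo-2-methoxybenzene
Conditions: NaH, BnBr, n-Bu4NI (cat.), THF–DMF, 0 °C to rt
Reagents that add atoms: benzyl bromide, BrCc1ccccc1
Why: Williamson etherification masks C3a–OH as a benzyl ether that tolerates organolithium, periodate, amine and acid and later falls together with the aryl benzyl ethers.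

Step 7
Reactants: 16 vanillin
Product: 17 4-[(tert-butyldimethylsilyl)oxy]-3-methoxybenzaldehyde
Conditions: TBSCl, imidazole, DMF, rt
Reagents that add atoms: tert-butyldimethylsilyl chloride, CC(C)(C)[Si](C)(C)Cl
Why: Imidazole-promoted silylation removes the acidic phenol proton so that the aldehyde can accept an aryllithium, and the aryl silyl ether can later be cleaved by fluoride without touching benzyl ethers.

Step 8
Reactants: 15 1-(benzyloxy)-4-{(2S)-2-[(benzyloxy)methyl]pent-4-en-1-yl}-5-bromo-2-methoxybenzene; 17 4-[(tert-butyldimethylsilyl)oxy]-3-methoxybenzaldehyde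
Product: 19 {4-(benzyloxy)-2-[(2S)-2-[(benzyloxy)methyl]pent-4-en-1-yl]-5-methoxyphenyl}{4-[(tert-butyldimethylsilyl)oxy]-3-methoxyphenyl}methanol (both carbinol epimers), via aryllithium 18 (not isolated)
Conditions: n-BuLi, THF, −78 °C; then 17, −78 to −40 °C; aq. NH4Cl
Reagents that add atoms: none
Why: Bromine–lithium exchange at −78 °C outruns deprotonation and carbolithiation, and 1,2-addition of the aryllithium to the non-enolizable aldehyde forms the C1–C8a bond; the uncontrolled carbinol configuration is of no consequence.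

Step 9
Reactants: 19 {4-(benzyloxy)-2-[(2S)-2-[(benzyloxy)methyl]pent-4-en-1-yl]-5-methoxyphenyl}{4-[(tert-butyldimethylsilyl)oxy]-3-methoxyphenyl}methanol
Product: 21 (3R)-3-[(benzyloxy)methyl]-4-{4-(benzyloxy)-2-[{4-[(tert-butyldimethylsilyl)oxy]-3-methoxyphenyl}(hydroxy)methyl]-5-methoxyphenyl}butanal, via vicinal diol 20 (not isolated)
Conditions: OsO4 (2 mol %), NaIO4, 2,6-lutidine, 1,4-dioxane–H2O (3:1), rt
Reagents that add atoms: sodium periodate, [Na+].[O-]I(=O)(=O)=O (its oxygen reaches the product through catalytic osmium tetroxide, O=[Os](=O)(=O)=O)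
Why: Lemieux–Johnson oxidation (dihydroxylation, then periodate glycol cleavage) turns the vinyl group into the C2a aldehyde, and it is placed before desilylation because periodate would oxidize a free guaiacol-type phenol.

Step 10
Reactants: 21 (3R)-3-[(benzyloxy)methyl]-4-{4-(benzyloxy)-2-[{4-[(tert-butyldimethylsilyl)oxy]-3-methoxyphenyl}(hydroxy)methyl]-5-methoxyphenyl}butanal
Product: 22 (3R)-3-[(benzyloxy)methyl]-4-{4-(benzyloxy)-2-[hydroxy(4-hydroxy-3-methoxyphenyl)methyl]-5-methoxyphenyl}butanal (both carbinol epimers)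
Conditions: n-Bu4NF, AcOH, THF, 0 °C; used without delay
Reagents that add atoms: none
Why: Fluoride cleaves an aryl silyl ether within minutes at 0 °C, and acetic acid buffering should keep the medium from enolizing the aldehyde or dehydrating the p-hydroxybenzhydrol.

Step 11
Reactants: 22 (3R)-3-[(benzyloxy)methyl]-4-{4-(benzyloxy)-2-[hydroxy(4-hydroxy-3-methoxyphenyl)methyl]-5-methoxyphenyl}butanal
Product: 25 (1S,2R,3R)-7-(benzyloxy)-3-[(benzyloxy)methyl]-1-(4-hydroxy-3-methoxyphenyl)-6-methoxy-1,2,3,4-tetrahydronaphthalene-2-carbaldehyde, via quinone methide enamine 23 (not isolated), via cyclized iminium ion 24 (not isolated)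
Conditions: pyrrolidine (0.2 equiv), CF3CO2H (0.5 equiv), CH2Cl2 (0.02 M), 0 °C to rt
Reagents that add atoms: none
Why: Trifluoroacetic acid ionizes either carbinol epimer of 22 with loss of water to the p-quinone methide (the free hydroxyl of the pendant ring is para to C1), while pyrrolidine condenses with the C2a aldehyde to the (E)-enamine, giving 23 with the nucleophilic C2 five atoms from the electrophilic C1. C2 adds to C1 in an intramolecular 1,6-conjugate addition, a 6-(enolexo)-exo-trig closure of ring B; the pendant ring rearomatizes to the phenol and iminium ion 24 is hydrolyzed by the water released earlier, returning the amine. The closest known reaction type is the secondary-amine-catalyzed alpha-alkylation of aldehydes by p-quinone methides generated in situ from p-hydroxybenzylic alcohols, run here intramolecularly in the manner of amine-catalyzed intramolecular Michael cyclizations. C1 is set relative to C3 by a chair-like transition state with the C3 benzyloxymethyl group and the quinone methide ring both pseudo-equatorial (1,3-cis); C2 is set by the equatorial (E)-enamine and, being alpha to the aldehyde, can still equilibrate to the all-trans (1S,2R,3R) isomer. The step needs C-alkylation within the molecule to outrun aldol self-condensation and capture of the quinone methide by nitrogen, oxygen or a second arene; high dilution, the reversibility of heteroatom addition under acid and the favorable six-membered closure should secure this, and C3 is not at risk because it is not alpha to the carbonyl.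

Step 12
Reactants: 25 (1S,2R,3R)-7-(benzyloxy)-3-[(benzyloxy)methyl]-1-(4-hydroxy-3-methoxyphenyl)-6-methoxy-1,2,3,4-tetrahydronaphthalene-2-carbaldehyde
Product: 26 [(1S,2R,3R)-7-(benzyloxy)-3-[(benzyloxy)methyl]-1-(4-hydroxy-3-methoxyphenyl)-6-methoxy-1,2,3,4-tetrahydronaphthalen-2-yl]methanol
Conditions: NaBH4, MeOH–THF, 0 °C
Reagents that add atoms: none
Why: Borohydride 1,2-reduction of the aldehyde gives the C2a carbinol and fixes C2 against further epimerization, while the phenol and benzyl ethers are inert.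

Step 13
Reactants: 26 [(1S,2R,3R)-7-(benzyloxy)-3-[(benzyloxy)methyl]-1-(4-hydroxy-3-methoxyphenyl)-6-methoxy-1,2,3,4-tetrahydronaphthalen-2-yl]methanol
Product: 27 [(1S,2R,3R)-7-(benzyloxy)-1-[4-(benzyloxy)-3-methoxyphenyl]-3-[(benzyloxy)methyl]-6-methoxy-1,2,3,4-tetrahydronaphthalen-2-yl]methanol
Conditions: BnBr, K2CO3, acetone, 50 °C
Reagents that add atoms: benzyl bromide, BrCc1ccccc1
Why: In this Williamson etherification K2CO3 deprotonates only the phenol and not the primary alcohol, so O-benzylation is chemoselective and the phenol cannot be acylated in the next step.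

Step 14
Reactants: 27 [(1S,2R,3R)-7-(benzyloxy)-1-[4-(benzyloxy)-3-methoxyphenyl]-3-[(benzyloxy)methyl]-6-methoxy-1,2,3,4-tetrahydronaphthalen-2-yl]methanol; 28 (E)-3-[4-(benzyloxy)phenyl]prop-2-enoic acid
Product: 29 [(1S,2R,3R)-7-(benzyloxy)-1-[4-(benzyloxy)-3-methoxyphenyl]-3-[(benzyloxy)methyl]-6-methoxy-1,2,3,4-tetrahydronaphthalen-2-yl]methyl (E)-3-[4-(benzyloxy)phenyl]prop-2-enoate
Conditions: DCC, DMAP (cat.), CH2Cl2, 0 °C to rt
Reagents that add atoms: none
Why: Steglich esterification acylates the only free hydroxyl, the C2a primary alcohol, without activating its carbon and without isomerizing the (E)-alkene.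

Step 15
Reactants: 29 [(1S,2R,3R)-7-(benzyloxy)-1-[4-(benzyloxy)-3-methoxyphenyl]-3-[(benzyloxy)methyl]-6-methoxy-1,2,3,4-tetrahydronaphthalen-2-yl]methyl (E)-3-[4-(benzyloxy)phenyl]prop-2-enoate
Product: 30 [(1S,2R,3R)-7-hydroxy-1-(4-hydroxy-3-methoxyphenyl)-3-(hydroxymethyl)-6-methoxy-1,2,3,4-tetrahydronaphthalen-2-yl]methyl (E)-3-(4-hydroxyphenyl)prop-2-enoate (CNP0403384.1)
Conditions: BCl3, C6HMe5, CH2Cl2, −78 to −40 °C; then CHCl3–MeOH
Reagents that add atoms: none
Why: Lewis-acid debenzylation with pentamethylbenzene as a non-basic benzyl-cation scavenger removes the three aryl and one alkyl benzyl ethers at low temperature while sparing the cinnamate C=C bond (which hydrogenolysis would reduce), the ester and the aryl methyl ethers.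

**Compound list**

1 | 4-(benzyloxy)-3-methoxybenzaldehyde (O-benzylvanillin) | COc1cc(C=O)ccc1OCc1ccccc1 | starting material
2 | 4-(benzyloxy)-2-bromo-5-methoxybenzaldehyde | COc1cc(C=O)c(Br)cc1OCc1ccccc1 | intermediate
3 | Meldrum's acid (2,2-dimethyl-1,3-dioxane-4,6-dione) | CC1(C)OC(=O)CC(=O)O1 | starting material
4 | 5-[4-(benzyloxy)-2-bromo-5-methoxybenzylidene]-2,2-dimethyl-1,3-dioxane-4,6-dione (formed in the flask) | COc1cc(C=C2C(=O)OC(C)(C)OC2=O)c(Br)cc1OCc1ccccc1 | intermediate
5 | 5-[4-(benzyloxy)-2-bromo-5-methoxybenzyl]-2,2-dimethyl-1,3-dioxane-4,6-dione (formed in the flask) | COc1cc(CC2C(=O)OC(C)(C)OC2=O)c(Br)cc1OCc1ccccc1 | intermediate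
6 | 2-[4-(benzyloxy)-2-bromo-5-methoxybenzyl]malonic acid (formed in the flask) | COc1cc(CC(C(=O)O)C(=O)O)c(Br)cc1OCc1ccccc1 | intermediate
7 | 3-[4-(benzyloxy)-2-bromo-5-methoxyphenyl]propanoic acid | COc1cc(CCC(=O)O)c(Br)cc1OCc1ccccc1 | intermediate
8 | (S)-4-benzyl-1,3-oxazolidin-2-one | O=C1N[C@@H](Cc2ccccc2)CO1 | starting material
9 | 3-[4-(benzyloxy)-2-bromo-5-methoxyphenyl]propanoic pivalic anhydride (formed in the flask) | COc1cc(CCC(=O)OC(=O)C(C)(C)C)c(Br)cc1OCc1ccccc1 | intermediate
10 | (4S)-4-benzyl-3-{3-[4-(benzyloxy)-2-bromo-5-methoxyphenyl]propanoyl}-1,3-oxazolidin-2-one | COc1cc(CCC(=O)N2[C@@H](Cc3ccccc3)COC2=O)c(Br)cc1OCc1ccccc1 | intermediate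
11 | allyl iodide (3-iodoprop-1-ene) | C=CCI | starting material
12 | sodium (Z)-enolate of imide 10 (formed in the flask) | COc1cc(C/C=C(\[O-])N2[C@@H](Cc3ccccc3)COC2=O)c(Br)cc1OCc1ccccc1.[Na+] | intermediate
13 | (4S)-4-benzyl-3-{(2S)-2-[4-(benzyloxy)-2-bromo-5-methoxybenzyl]pent-4-enoyl}-1,3-oxazolidin-2-one | COc1cc(C[C@H](CC=C)C(=O)N2[C@@H](Cc3ccccc3)COC2=O)c(Br)cc1OCc1ccccc1 | intermediate
14 | (2S)-2-[4-(benzyloxy)-2-bromo-5-methoxybenzyl]pent-4-en-1-ol | COc1cc(C[C@H](CC=C)CO)c(Br)cc1OCc1ccccc1 | intermediate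
15 | 1-(benzyloxy)-4-{(2S)-2-[(benzyloxy)methyl]pent-4-en-1-yl}-5-bromo-2-methoxybenzene | COc1cc(C[C@H](CC=C)COCc2ccccc2)c(Br)cc1OCc1ccccc1 | intermediate
16 | vanillin | COc1cc(C=O)ccc1O | starting material
17 | 4-[(tert-butyldimethylsilyl)oxy]-3-methoxybenzaldehyde | COc1cc(C=O)ccc1O[Si](C)(C)C(C)(C)C | intermediate
18 | aryllithium from 15, lithium in place of bromine (formed in the flask) | COc1cc(C[C@H](CC=C)COCc2ccccc2)c([Li])cc1OCc1ccccc1 | intermediate
19 | {4-(benzyloxy)-2-[(2S)-2-[(benzyloxy)methyl]pent-4-en-1-yl]-5-methoxyphenyl}{4-[(tert-butyldimethylsilyl)oxy]-3-methoxyphenyl}methanol (both carbinol epimers) | COc1cc(C(O)c2cc(OCc3ccccc3)c(OC)cc2C[C@H](CC=C)COCc2ccccc2)ccc1O[Si](C)(C)C(C)(C)C | intermediate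
20 | (4R)-4-[(benzyloxy)methyl]-5-{4-(benzyloxy)-2-[{4-[(tert-butyldimethylsilyl)oxy]-3-methoxyphenyl}(hydroxy)methyl]-5-methoxyphenyl}pentane-1,2-diol (epimers at C2 and at the diaryl carbinol; formed in the flask) | COc1cc(C(O)c2cc(OCc3ccccc3)c(OC)cc2C[C@@H](COCc2ccccc2)CC(O)CO)ccc1O[Si](C)(C)C(C)(C)C | intermediate
21 | (3R)-3-[(benzyloxy)methyl]-4-{4-(benzyloxy)-2-[{4-[(tert-butyldimethylsilyl)oxy]-3-methoxyphenyl}(hydroxy)methyl]-5-methoxyphenyl}butanal (both carbinol epimers) | COc1cc(C(O)c2cc(OCc3ccccc3)c(OC)cc2C[C@@H](COCc2ccccc2)CC=O)ccc1O[Si](C)(C)C(C)(C)C | intermediate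
22 | (3R)-3-[(benzyloxy)methyl]-4-{4-(benzyloxy)-2-[hydroxy(4-hydroxy-3-methoxyphenyl)methyl]-5-methoxyphenyl}butanal (both carbinol epimers) | COc1cc(C(O)c2cc(OCc3ccccc3)c(OC)cc2C[C@@H](COCc2ccccc2)CC=O)ccc1O | intermediate
23 | 4-{[4-(benzyloxy)-2-{(2R,3E)-2-[(benzyloxy)methyl]-4-(pyrrolidin-1-yl)but-3-en-1-yl}-5-methoxyphenyl]methylidene}-2-methoxycyclohexa-2,5-dien-1-one (formed in the flask) | COC1=CC(=Cc2cc(OCc3ccccc3)c(OC)cc2C[C@@H](COCc2ccccc2)/C=C/N2CCCC2)C=CC1=O | intermediate
24 | 1-{[(1S,2R,3R)-7-(benzyloxy)-3-[(benzyloxy)methyl]-1-(4-hydroxy-3-methoxyphenyl)-6-methoxy-1,2,3,4-tetrahydronaphthalen-2-yl]methylidene}pyrrolidin-1-ium trifluoroacetate (formed in the flask) | COc1cc([C@H]2c3cc(OCc4ccccc4)c(OC)cc3C[C@@H](COCc3ccccc3)[C@@H]2C=[N+]2CCCC2)ccc1O.[O-]C(=O)C(F)(F)F | intermediate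
25 | (1S,2R,3R)-7-(benzyloxy)-3-[(benzyloxy)methyl]-1-(4-hydroxy-3-methoxyphenyl)-6-methoxy-1,2,3,4-tetrahydronaphthalene-2-carbaldehyde | COc1cc([C@H]2c3cc(OCc4ccccc4)c(OC)cc3C[C@@H](COCc3ccccc3)[C@@H]2C=O)ccc1O | intermediate
26 | [(1S,2R,3R)-7-(benzyloxy)-3-[(benzyloxy)methyl]-1-(4-hydroxy-3-methoxyphenyl)-6-methoxy-1,2,3,4-tetrahydronaphthalen-2-yl]methanol | COc1cc([C@H]2c3cc(OCc4ccccc4)c(OC)cc3C[C@@H](COCc3ccccc3)[C@@H]2CO)ccc1O | intermediate
27 | [(1S,2R,3R)-7-(benzyloxy)-1-[4-(benzyloxy)-3-methoxyphenyl]-3-[(benzyloxy)methyl]-6-methoxy-1,2,3,4-tetrahydronaphthalen-2-yl]methanol | COc1cc([C@H]2c3cc(OCc4ccccc4)c(OC)cc3C[C@@H](COCc3ccccc3)[C@@H]2CO)ccc1OCc1ccccc1 | intermediate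
28 | (E)-3-[4-(benzyloxy)phenyl]prop-2-enoic acid | O=C(O)/C=C/c1ccc(OCc2ccccc2)cc1 | starting material
29 | [(1S,2R,3R)-7-(benzyloxy)-1-[4-(benzyloxy)-3-methoxyphenyl]-3-[(benzyloxy)methyl]-6-methoxy-1,2,3,4-tetrahydronaphthalen-2-yl]methyl (E)-3-[4-(benzyloxy)phenyl]prop-2-enoate | COc1cc([C@H]2c3cc(OCc4ccccc4)c(OC)cc3C[C@@H](COCc3ccccc3)[C@@H]2COC(=O)/C=C/c2ccc(OCc3ccccc3)cc2)ccc1OCc1ccccc1 | intermediate
30 | [(1S,2R,3R)-7-hydroxy-1-(4-hydroxy-3-methoxyphenyl)-3-(hydroxymethyl)-6-methoxy-1,2,3,4-tetrahydronaphthalen-2-yl]methyl (E)-3-(4-hydroxyphenyl)prop-2-enoate | COc1cc([C@H]2c3cc(O)c(OC)cc3C[C@@H](CO)[C@@H]2COC(=O)/C=C/c2ccc(O)cc2)ccc1O | target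

**Totals**

Total step count: 15. Longest linear sequence: 14 steps (steps 1–6 and 8–15, from 1 to 30).

**Steps most likely to fail**

Step 11. The enamine may undergo aldol self-condensation, the quinone methide may be captured by nitrogen, oxygen or a second arene faster than ring B closes, or the two faces of C1 may be poorly discriminated. The fallback sets out from 21 and comes back at 25; it makes the same C1–C2 bond by an intramolecular Mukaiyama-type alkylation with a preformed nucleophile. Aldehyde 21 with TBSOTf and Et3N (CH2Cl2, 0 °C to rt) should give the silyl enol ether whose carbinol is also silylated, the tris-silyl enol ether F1. Catalytic TMSOTf in CH2Cl2 at −78 °C would ionize the benzhydryl silyl ether to the diarylmethyl cation, which the enol ether captures in the same six-membered closure at low temperature, giving the O-silylated tetralin aldehyde F2. n-Bu4NF/AcOH in THF then frees the phenol and returns the route to 25.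

Step 10. Fluoride-induced enolization and aldol condensation of the free aldehyde, or premature dehydration and oligomerization of the p-hydroxybenzhydrol during isolation, may erode the precursor. The fallback sets out from 21 and comes back at 25; both reactive groups are masked before the fluoride step. HC(OMe)3 and pyridinium p-toluenesulfonate in MeOH should convert 21 into the dimethyl acetal in which the carbinol has become its methyl ether (acetalization and SN1 etherification), the acetal methyl ether F3. n-Bu4NF in THF then gives the storable phenol F4. Under the conditions of step 11 with a few equivalents of water, acid hydrolyzes the acetal and ionizes the benzhydryl methyl ether to the same quinone methide, so F4 should close directly to 25 with loss of methanol.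

Step 15. Cleavage of the primary alkyl benzyl ether may be incomplete, or the Lewis acid may cause acyl migration to C3a–OH or loss of the ester. The fallback sets out from 27 and comes back at 30; the benzyl groups are removed by hydrogenolysis before the C=C bond exists. Heating 27 with Meldrum's acid in toluene should give the hydrogen malonate F5. H2 over Pd/C (EtOAc–MeOH) removes all three benzyl groups and gives the debenzylated hydrogen malonate F6. Knoevenagel–Doebner condensation of F6 with 4-hydroxybenzaldehyde (pyridine, catalytic piperidine) then builds the (E)-4-hydroxycinnamate with decarboxylation and gives 30 directly.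

**Further compounds**

F1 | step 11 | tert-butyldimethylsilyl enol ether of 21 with the carbinol as its tert-butyldimethylsilyl ether (enol ether geometry and carbinol epimers mixed) | COc1cc(C(O[Si](C)(C)C(C)(C)C)c2cc(OCc3ccccc3)c(OC)cc2C[C@@H](COCc2ccccc2)C=CO[Si](C)(C)C(C)(C)C)ccc1O[Si](C)(C)C(C)(C)C
F2 | step 11 | (1S,2R,3R)-7-(benzyloxy)-3-[(benzyloxy)methyl]-1-{4-[(tert-butyldimethylsilyl)oxy]-3-methoxyphenyl}-6-methoxy-1,2,3,4-tetrahydronaphthalene-2-carbaldehyde | COc1cc([C@H]2c3cc(OCc4ccccc4)c(OC)cc3C[C@@H](COCc3ccccc3)[C@@H]2C=O)ccc1O[Si](C)(C)C(C)(C)C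
F3 | step 10 | dimethyl acetal of 21 with the diaryl carbinol as its methyl ether (3R; both ether epimers) | COc1cc(C(OC)c2cc(OCc3ccccc3)c(OC)cc2C[C@@H](COCc2ccccc2)CC(OC)OC)ccc1O[Si](C)(C)C(C)(C)C
F4 | step 10 | desilylated phenol of F3 | COc1cc(C(OC)c2cc(OCc3ccccc3)c(OC)cc2C[C@@H](COCc2ccccc2)CC(OC)OC)ccc1O
F5 | step 15 | hydrogen malonate of alcohol 27 at C2a–O | COc1cc([C@H]2c3cc(OCc4ccccc4)c(OC)cc3C[C@@H](COCc3ccccc3)[C@@H]2COC(=O)CC(=O)O)ccc1OCc1ccccc1
F6 | step 15 | hydrogen malonate at C2a–O with both phenols and C3a–OH free | COc1cc([C@H]2c3cc(O)c(OC)cc3C[C@@H](CO)[C@@H]2COC(=O)CC(=O)O)ccc1O
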